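The route rests on forming the C5–O bond last, on the finished flavone. In ring A, C5–H is the one C–H bond peri to the C4 carbonyl oxygen of ring C, and the only one that can close a five-membered ruthenacycle with that oxygen. A carbonyl-directed, ruthenium-catalysed hydroxylation therefore adds the crowded 5-oxygen in one operation and keeps it distinct from O7 and O5'. The precursor is the 6-methoxyflavone whose 7- and 5'-hydroxyls are masked as pivalates, assembled from O-benzylisovanillin and 3-hydroxy-4,5-dimethoxybenzaldehyde through a chalcone. Methylation of the new hydroxyl and ester methanolysis finish the target.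

Key step: step 8

Remarks on the chemistry:
- Ring A must come from the isovanillin series. Baeyer–Villiger oxidation and acetylation ortho to the new hydroxyl turn the 4-methoxy group into the C6 methoxy group and the 3-oxygen into O7 of the flavone; the vanillin series would transpose these two substituents.
- O-Benzylisovanillin (1) is assumed to be bought; it is an article of commerce.
- Benzyl ethers serve up to the flavone and are then exchanged for pivalates, because ethers would neither survive hot TFA nor temper the rings against the oxidant. The ring B aldehyde enters directly through a chalcone, so no oxidation to the acid is needed.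
- The target has no stereocentre. The E double bond of chalcone 9 is the only stereo-element on the way and is consumed in step 5.

Step 1
Reactants: 1 3-(benzyloxy)-4-methoxybenzaldehyde
Product: 3 3-(benzyloxy)-4-methoxyphenol, via aryl formate 2 (not isolated)
Conditions: mCPBA, CH2Cl2, 0 °C to rt; then MeOH, Et3N (cat.), rt
Reagents that add atoms: 3-chloroperoxybenzoic acid (mCPBA), O=C(OO)c1cccc(Cl)c1
Why: Baeyer–Villiger oxidation of an electron-rich benzaldehyde, in which the 4-methoxyaryl group migrates in preference to hydrogen, should give aryl formate 2, and amine-catalysed methanolysis then frees the phenol without touching the benzyl ether.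

Step 2
Reactants: 3 3-(benzyloxy)-4-methoxyphenol; 4 acetic acid
Product: 5 1-[4-(benzyloxy)-2-hydroxy-5-methoxyphenyl]ethan-1-one
Conditions: AcOH, BF3·OEt2, 70 °C; then H2O
Reagents that add atoms: acetic acid, CC(=O)O
Why: Boron trifluoride-promoted Friedel–Crafts ortho-acetylation of the phenol should go to C6, the position para to the benzyloxy group, because the other ortho position is flanked by two oxygen substituents and the product is a stable chelated ortho-hydroxy ketone.

Step 3
Reactants: 6 3-hydroxy-4,5-dimethoxybenzaldehyde; 7 benzyl bromide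
Product: 8 3-(benzyloxy)-4,5-dimethoxybenzaldehyde
Conditions: BnBr, K2CO3, DMF, rt
Reagents that add atoms: benzyl bromide, BrCc1ccccc1
Why: Williamson ether synthesis on the single phenolic hydroxyl, so that ring B carries no free phenol through the iodine-mediated cyclisation.

Step 4
Reactants: 5 1-[4-(benzyloxy)-2-hydroxy-5-methoxyphenyl]ethan-1-one; 8 3-(benzyloxy)-4,5-dimethoxybenzaldehyde
Product: 9 (E)-1-[4-(benzyloxy)-2-hydroxy-5-methoxyphenyl]-3-[3-(benzyloxy)-4,5-dimethoxyphenyl]prop-2-en-1-one
Conditions: KOH, EtOH/H2O, rt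
Reagents that add atoms: none
Why: Claisen–Schmidt condensation (crossed aldol followed by E1cB dehydration) between the methyl ketone and the non-enolisable aldehyde should give the thermodynamically favoured E enone, the chelated 2-hydroxyl needing no protection.

Step 5
Reactants: 9 (E)-1-[4-(benzyloxy)-2-hydroxy-5-methoxyphenyl]-3-[3-(benzyloxy)-4,5-dimethoxyphenyl]prop-2-en-1-one
Product: 10 7-(benzyloxy)-2-[3-(benzyloxy)-4,5-dimethoxyphenyl]-6-methoxy-4H-chromen-4-one
Conditions: I2 (10 mol %), DMSO, 130 °C
Reagents that add atoms: none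
Why: Iodine-catalysed oxidative cyclisation of a 2'-hydroxychalcone in DMSO (oxa-Michael ring closure followed by dehydrogenation, with DMSO regenerating iodine) is a standard flavone synthesis and leaves aryl benzyl and methyl ethers intact.

Step 6
Reactants: 10 7-(benzyloxy)-2-[3-(benzyloxy)-4,5-dimethoxyphenyl]-6-methoxy-4H-chromen-4-one
Product: 11 7-hydroxy-2-(3-hydroxy-4,5-dimethoxyphenyl)-6-methoxy-4H-chromen-4-one
Conditions: H2 (1 atm), 10% Pd/C, THF/MeOH, rt
Reagents that add atoms: none
Why: Catalytic hydrogenolysis should cleave both aryl benzyl ethers, and the reaction is stopped after uptake of two equivalents of hydrogen because the conjugated C2–C3 double bond of a flavone is reduced much more slowly under these conditions.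

Step 7
Reactants: 11 7-hydroxy-2-(3-hydroxy-4,5-dimethoxyphenyl)-6-methoxy-4H-chromen-4-one; 12 pivaloyl chloride
Product: 13 2-[3,4-dimethoxy-5-(pivaloyloxy)phenyl]-6-methoxy-4-oxo-4H-chromen-7-yl pivalate
Conditions: PivCl, Et3N, DMAP (cat.), CH2Cl2, 0 °C to rt
Reagents that add atoms: pivaloyl chloride, CC(C)(C)C(Cl)=O
Why: DMAP-catalysed O-acylation (esterification) of the two free phenols should go to completion, since neither is chelated to the carbonyl group while C5 is still unsubstituted.

Step 8
Reactants: 13 2-[3,4-dimethoxy-5-(pivaloyloxy)phenyl]-6-methoxy-4-oxo-4H-chromen-7-yl pivalate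
Product: 15 2-[3,4-dimethoxy-5-(pivaloyloxy)phenyl]-5-hydroxy-6-methoxy-4-oxo-4H-chromen-7-yl pivalate, via C5 trifluoroacetate 14 (not isolated)
Conditions: [RuCl2(p-cymene)]2 (5 mol %), PhI(OCOCF3)2 (2 equiv), TFA/TFAA, 80 °C; then H2O
Reagents that add atoms: [bis(trifluoroacetoxy)iodo]benzene, O=C(OI(OC(=O)C(F)(F)F)c1ccccc1)C(F)(F)F
Why: The divalent ruthenium trifluoroacetate formed from [RuCl2(p-cymene)]2 in TFA binds the C4 carbonyl oxygen and cleaves the peri C5–H bond by carboxylate-assisted concerted metalation–deprotonation, giving a five-membered ruthenacycle (Ru–O=C4–C4a–C5). PhI(OCOCF3)2 oxidises this to a tetravalent ruthenium trifluoroacetate, C–O reductive elimination releases the C5 trifluoroacetate 14 and the divalent catalyst, and water cleaves the labile aryl trifluoroacetate to the chelated phenol 15 on work-up. The closest known reaction type is the ketone-directed, ruthenium-catalysed ortho C–H hydroxylation of aryl ketones, which has been used at the peri position of chromones and flavones. No ring of the product is closed and no stereocentre is formed. The step needs oxygenation at C5 and not at C8, C3, C2' or C6': only C5–H can reach the C4 oxygen through a five-membered chelate (C3–H would need a four-membered one), while the two pivalates and protonation of ring C in TFA lower the electron density of rings A and B enough to hold back undirected oxidation by the trivalent iodine reagent. Capture of the new oxygen as a trifluoroacetate in TFAA should protect it from over-oxidation until work-up.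

Step 9
Reactants: 15 2-[3,4-dimethoxy-5-(pivaloyloxy)phenyl]-5-hydroxy-6-methoxy-4-oxo-4H-chromen-7-yl pivalate; 16 iodomethane
Product: 17 2-[3,4-dimethoxy-5-(pivaloyloxy)phenyl]-5,6-dimethoxy-4-oxo-4H-chromen-7-yl pivalate
Conditions: MeI, Ag2O, DMF, rt to 40 °C, dark
Reagents that add atoms: iodomethane, CI
Why: Purdie-type O-methylation, in which Ag2O activates the iodide and takes up the acid under neutral conditions, should methylate the hydrogen-bonded 5-hydroxyl without a base that could cleave or transfer the aryl pivalates.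

Step 10
Reactants: 17 2-[3,4-dimethoxy-5-(pivaloyloxy)phenyl]-5,6-dimethoxy-4-oxo-4H-chromen-7-yl pivalate
Product: 18 7-hydroxy-2-(3-hydroxy-4,5-dimethoxyphenyl)-5,6-dimethoxy-4H-chromen-4-one (7,5'-dihydroxy-5,6,3',4'-tetramethoxyflavone)
Conditions: K2CO3, MeOH, rt; then aq. NH4Cl
Reagents that add atoms: none
Why: Base-mediated transesterification (methanolysis) of the two aryl pivalates should release both phenols, while the four aryl methyl ethers and the chromone ring are inert to methanolic carbonate at room temperature.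

Compound list
1 | 3-(benzyloxy)-4-methoxybenzaldehyde (O-benzylisovanillin) | COc1ccc(C=O)cc1OCc1ccccc1 | starting material
2 | 3-(benzyloxy)-4-methoxyphenyl formate | COc1ccc(OC=O)cc1OCc1ccccc1 | intermediate
3 | 3-(benzyloxy)-4-methoxyphenol | COc1ccc(O)cc1OCc1ccccc1 | intermediate
4 | acetic acid | CC(=O)O | starting material
5 | 1-[4-(benzyloxy)-2-hydroxy-5-methoxyphenyl]ethan-1-one | CC(=O)c1cc(OC)c(OCc2ccccc2)cc1O | intermediate
6 | 3-hydroxy-4,5-dimethoxybenzaldehyde | COc1cc(C=O)cc(O)c1OC | starting material
7 | benzyl bromide | BrCc1ccccc1 | starting material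
8 | 3-(benzyloxy)-4,5-dimethoxybenzaldehyde | COc1cc(C=O)cc(OCc2ccccc2)c1OC | intermediate
9 | (E)-1-[4-(benzyloxy)-2-hydroxy-5-methoxyphenyl]-3-[3-(benzyloxy)-4,5-dimethoxyphenyl]prop-2-en-1-one | COc1cc(/C=C/C(=O)c2cc(OC)c(OCc3ccccc3)cc2O)cc(OCc2ccccc2)c1OC | intermediate
10 | 7-(benzyloxy)-2-[3-(benzyloxy)-4,5-dimethoxyphenyl]-6-methoxy-4H-chromen-4-one | COc1cc(-c2cc(=O)c3cc(OC)c(OCc4ccccc4)cc3o2)cc(OCc2ccccc2)c1OC | intermediate
11 | 7-hydroxy-2-(3-hydroxy-4,5-dimethoxyphenyl)-6-methoxy-4H-chromen-4-one | COc1cc(-c2cc(=O)c3cc(OC)c(O)cc3o2)cc(O)c1OC | intermediate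
12 | pivaloyl chloride | CC(C)(C)C(Cl)=O | starting material
13 | 2-[3,4-dimethoxy-5-(pivaloyloxy)phenyl]-6-methoxy-4-oxo-4H-chromen-7-yl pivalate | O=c1cc(-c2cc(OC)c(OC)c(OC(=O)C(C)(C)C)c2)oc2cc(OC(=O)C(C)(C)C)c(OC)cc12 | intermediate
14 | 2-[3,4-dimethoxy-5-(pivaloyloxy)phenyl]-6-methoxy-4-oxo-5-(trifluoroacetoxy)-4H-chromen-7-yl pivalate | O=c1cc(-c2cc(OC)c(OC)c(OC(=O)C(C)(C)C)c2)oc2cc(OC(=O)C(C)(C)C)c(OC)c(OC(=O)C(F)(F)F)c12 | intermediate
15 | 2-[3,4-dimethoxy-5-(pivaloyloxy)phenyl]-5-hydroxy-6-methoxy-4-oxo-4H-chromen-7-yl pivalate | O=c1cc(-c2cc(OC)c(OC)c(OC(=O)C(C)(C)C)c2)oc2cc(OC(=O)C(C)(C)C)c(OC)c(O)c12 | intermediate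
16 | iodomethane | CI | starting material
17 | 2-[3,4-dimethoxy-5-(pivaloyloxy)phenyl]-5,6-dimethoxy-4-oxo-4H-chromen-7-yl pivalate | O=c1cc(-c2cc(OC)c(OC)c(OC(=O)C(C)(C)C)c2)oc2cc(OC(=O)C(C)(C)C)c(OC)c(OC)c12 | intermediate
18 | 7-hydroxy-2-(3-hydroxy-4,5-dimethoxyphenyl)-5,6-dimethoxy-4H-chromen-4-one | COc1cc(-c2cc(=O)c3c(OC)c(OC)c(O)cc3o2)cc(O)c1OC | target

Total step count: 10. Longest linear sequence: 9 steps (steps 1, 2 and 4 to 10; step 3 is a one-step side branch).

Steps most likely to fail

Step 8. Undirected oxidation of the oxygenated rings by the trivalent iodine reagent, or ester-directed metalation ortho to a pivalate, could outrun the carbonyl-directed pathway. The fallback abandons late C–H oxygenation and carries the 5-oxygen in from the arene. It sets out from 8 and comes back to the route at 18.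
- Baeyer–Villiger oxidation of 8 (mCPBA; then MeOH, Et3N) would give 3-(benzyloxy)-4,5-dimethoxyphenol F2 by way of 3-(benzyloxy)-4,5-dimethoxyphenyl formate F1.
- Hydrogenolysis (H2, Pd/C) would give 4,5-dimethoxybenzene-1,3-diol F3.
- Acetylation (AcOH, BF3·OEt2) at the position ortho to one hydroxyl and para to the other would give 1-(2,4-dihydroxy-5,6-dimethoxyphenyl)ethan-1-one F4.
- Benzylation of the non-chelated 4-hydroxyl (BnBr, K2CO3, acetone) would give 1-[4-(benzyloxy)-2-hydroxy-5,6-dimethoxyphenyl]ethan-1-one F5.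
- Claisen–Schmidt condensation with a second portion of 8 (KOH, EtOH) would give (E)-1-[4-(benzyloxy)-2-hydroxy-5,6-dimethoxyphenyl]-3-[3-(benzyloxy)-4,5-dimethoxyphenyl]prop-2-en-1-one F6.
- Iodine-catalysed cyclisation in DMSO would give 7-(benzyloxy)-2-[3-(benzyloxy)-4,5-dimethoxyphenyl]-5,6-dimethoxy-4H-chromen-4-one F7, and hydrogenolysis of both benzyl ethers would give 18.

Step 2. The Lewis acid could cause loss or migration of the benzyl group during the acylation. The fallback acylates without a protecting group and restores the ether afterwards by a regioselective alkylation. It sets out from 3 and comes back at 5.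
- Hydrogenolysis of 3 (H2, Pd/C, EtOAc) would give 4-methoxybenzene-1,3-diol F8.
- Friedel–Crafts acetylation (AcOH, BF3·OEt2) ortho to one hydroxyl and para to the other would give 1-(2,4-dihydroxy-5-methoxyphenyl)ethan-1-one F9.
- Alkylation with one equivalent of BnBr (K2CO3, acetone, reflux) should occur only at the non-chelated 4-hydroxyl and return 5.

Step 9. Alkylation of the strongly hydrogen-bonded 5-hydroxyl, flanked by the carbonyl group and the 6-methoxy group, could be sluggish, and prolonged reaction risks ester loss followed by over-methylation. The fallback exchanges the esters for base-stable acetals so that forcing basic methylation becomes possible. It sets out from 15 and comes back at 18.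
- Methanolysis of 15 (K2CO3, MeOH) would give 5,7-dihydroxy-2-(3-hydroxy-4,5-dimethoxyphenyl)-6-methoxy-4H-chromen-4-one F10.
- MOMCl and i-Pr2NEt in CH2Cl2 should cap only the two non-chelated hydroxyls, giving 5-hydroxy-6-methoxy-7-(methoxymethoxy)-2-[3,4-dimethoxy-5-(methoxymethoxy)phenyl]-4H-chromen-4-one F11.
- Me2SO4 and K2CO3 in refluxing acetone would give 5,6-dimethoxy-7-(methoxymethoxy)-2-[3,4-dimethoxy-5-(methoxymethoxy)phenyl]-4H-chromen-4-one F12.
- HCl in MeOH at 50 °C would remove both acetals and give 18.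

Further compounds
F1 | step 8 | 3-(benzyloxy)-4,5-dimethoxyphenyl formate | COc1cc(OC=O)cc(OCc2ccccc2)c1OC
F2 | step 8 | 3-(benzyloxy)-4,5-dimethoxyphenol | COc1cc(O)cc(OCc2ccccc2)c1OC
F3 | step 8 | 4,5-dimethoxybenzene-1,3-diol | COc1cc(O)cc(O)c1OC
F4 | step 8 | 1-(2,4-dihydroxy-5,6-dimethoxyphenyl)ethan-1-one | CC(=O)c1c(O)cc(O)c(OC)c1OC
F5 | step 8 | 1-[4-(benzyloxy)-2-hydroxy-5,6-dimethoxyphenyl]ethan-1-one | CC(=O)c1c(O)cc(OCc2ccccc2)c(OC)c1OC
F6 | step 8 | (E)-1-[4-(benzyloxy)-2-hydroxy-5,6-dimethoxyphenyl]-3-[3-(benzyloxy)-4,5-dimethoxyphenyl]prop-2-en-1-one | COc1cc(/C=C/C(=O)c2c(O)cc(OCc3ccccc3)c(OC)c2OC)cc(OCc2ccccc2)c1OC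
F7 | step 8 | 7-(benzyloxy)-2-[3-(benzyloxy)-4,5-dimethoxyphenyl]-5,6-dimethoxy-4H-chromen-4-one | COc1cc(-c2cc(=O)c3c(OC)c(OC)c(OCc4ccccc4)cc3o2)cc(OCc2ccccc2)c1OC
F8 | step 2 | 4-methoxybenzene-1,3-diol | COc1ccc(O)cc1O
F9 | step 2 | 1-(2,4-dihydroxy-5-methoxyphenyl)ethan-1-one | CC(=O)c1cc(OC)c(O)cc1O
F10 | step 9 | 5,7-dihydroxy-2-(3-hydroxy-4,5-dimethoxyphenyl)-6-methoxy-4H-chromen-4-one | COc1cc(-c2cc(=O)c3c(O)c(OC)c(O)cc3o2)cc(O)c1OC
F11 | step 9 | 5-hydroxy-6-methoxy-7-(methoxymethoxy)-2-[3,4-dimethoxy-5-(methoxymethoxy)phenyl]-4H-chromen-4-one | COCOc1cc(-c2cc(=O)c3c(O)c(OC)c(OCOC)cc3o2)cc(OC)c1OC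
F12 | step 9 | 5,6-dimethoxy-7-(methoxymethoxy)-2-[3,4-dimethoxy-5-(methoxymethoxy)phenyl]-4H-chromen-4-one | COCOc1cc(-c2cc(=O)c3c(OC)c(OC)c(OCOC)cc3o2)cc(OC)c1OC
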